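Rings: A = 1,4-phenylene, B = 1,2,3-trisubstituted phenol ring, C = 1,3-phenylene bearing the CH2 next to the carbonyl, D = catechol ring bearing the C=O; the last move is O-demethylation of the tri-O-methyl macrocycle.
The 18-membered ring is closed at the ArCH2–CH2Ar bond between rings A and B by ring-closing metathesis of an open-chain bis-styrene, followed in the same flask by ruthenium hydride hydrogenation, so one operation delivers the macrocycle and its saturated bridge.
Enabling feature: both carbons of that bridge are benzylic (one para to the ether oxygen on ring A, one ortho to the ether oxygen on ring B), so at the alkene level the bond is a stilbene C=C that two aryl vinyl groups form with loss of ethylene; the 2-aryloxystyrene of ring B can hold ruthenium as a chelated benzylidene, and the two diaryl ether oxygens plus the meta-linked C(=O)–CH2 bridge of rings D and C fold the chain so the vinyl ends meet.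
The bis-styrene is cut at the C(=O)–CH2 bond: a benzylic Grignard reagent (rings B and C) adds to a Weinreb amide (rings A and D).
Diaryl ethers: ring A–O–ring D by Chan–Lam–Evans coupling of a gallate-derived phenol, ring B–O–ring C by SNAr on 2-fluoro-3-methoxybenzaldehyde; all four benzene rings are bought and the macrocycle is the only ring formed, last.
Key step: step 7

Assumption: the phenols are carried as methyl ethers, and the non-isolated macrocyclic stilbene is drawn as the E isomer that styrene metathesis normally favours; its geometry is of no consequence because the alkene is hydrogenated in the same flask.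

Step 1
Reactants: 1 methyl 3-hydroxy-4,5-dimethoxybenzoate; 2 (4-ethenylphenyl)boronic acid
Product: 3 methyl 3-(4-ethenylphenoxy)-4,5-dimethoxybenzoate
Conditions: Cu(OAc)2 (1 equiv), pyridine (5 equiv), 4 Å MS, CH2Cl2, air, rt
Reagents that add atoms: none
Why: Chan–Lam–Evans oxidative C–O coupling, in which the aryl group passes from boron to a copper phenoxide and C–O reductive elimination follows at room temperature, with air returning copper to the divalent acetate, should arylate the mono-ortho-substituted phenol without touching the ester or the vinyl group.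

Step 2
Reactants: 3 methyl 3-(4-ethenylphenoxy)-4,5-dimethoxybenzoate
Product: 4 3-(4-ethenylphenoxy)-N,4,5-trimethoxy-N-methylbenzamide (Weinreb amide)
Conditions: MeNHOMe·HCl (1.5 equiv), iPrMgCl (3 equiv), THF, −20 °C to 0 °C
Reagents that add atoms: N,O-dimethylhydroxylamine hydrochloride, CNOC.Cl
Why: Weinreb amide synthesis by direct aminolysis of the methyl ester with the chloromagnesium amide formed in the flask, which should add to the ester faster than iPrMgCl does at this temperature and leaves the styrene untouched.

Step 3
Reactants: 5 2-fluoro-3-methoxybenzaldehyde; 6 3-(hydroxymethyl)phenol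
Product: 7 2-[3-(hydroxymethyl)phenoxy]-3-methoxybenzaldehyde
Conditions: K2CO3, DMF, 110 °C
Reagents that add atoms: none
Why: Nucleophilic aromatic substitution (SNAr, addition–elimination) should work because the fluoride is activated by the ortho formyl group and K2CO3 ionises only the phenol, so the benzylic alcohol stays free.

Step 4
Reactants: 7 2-[3-(hydroxymethyl)phenoxy]-3-methoxybenzaldehyde
Product: 8 [3-(2-ethenyl-6-methoxyphenoxy)phenyl]methanol
Conditions: Ph3PCH3Br (2.5 equiv), KOtBu (2.5 equiv), THF, 0 °C to rt
Reagents that add atoms: methyltriphenylphosphonium bromide, C[P+](c1ccccc1)(c1ccccc1)c1ccccc1.[Br-]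
Why: Wittig methylenation of the aryl aldehyde with the non-stabilised ylide should give the styrene, the excess base merely holding the benzylic alcohol as its alkoxide until work-up.

Step 5
Reactants: 8 [3-(2-ethenyl-6-methoxyphenoxy)phenyl]methanol
Product: 9 2-[3-(chloromethyl)phenoxy]-1-ethenyl-3-methoxybenzene
Conditions: PPh3, CCl4, CH2Cl2, 0 °C to 40 °C
Reagents that add atoms: carbon tetrachloride, ClC(Cl)(Cl)Cl
Why: Appel reaction, in which chloride displaces the alkoxyphosphonium ion by SN2 at the primary benzylic carbon, runs under neutral conditions that should spare the electron-rich styrene.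

Step 6
Reactants: 9 2-[3-(chloromethyl)phenoxy]-1-ethenyl-3-methoxybenzene; 4 3-(4-ethenylphenoxy)-N,4,5-trimethoxy-N-methylbenzamide
Product: 11 2-[3-(2-ethenyl-6-methoxyphenoxy)phenyl]-1-[3-(4-ethenylphenoxy)-4,5-dimethoxyphenyl]ethan-1-one (bis-styrene seco ketone), via benzylic Grignard reagent 10 (not isolated)
Conditions: Mg turnings (3 equiv), 2-MeTHF, 0 °C, slow addition of 9; then 4, THF, −10 °C to rt; aq. NH4Cl
Reagents that add atoms: none
Why: Magnesium insertion into the benzylic chloride followed by Weinreb ketone synthesis should give the aryl benzyl ketone directly, because the N-methoxy chelate stops the acyl substitution at the ketone oxidation level and the styrenes are inert to the Grignard reagent.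

Step 7
Reactants: 11 2-[3-(2-ethenyl-6-methoxyphenoxy)phenyl]-1-[3-(4-ethenylphenoxy)-4,5-dimethoxyphenyl]ethan-1-one
Product: 13 tri-O-methylmarchantin G (saturated 18-membered macrocyclic ketone), via macrocyclic E-stilbene ketone 12 (not isolated)
Conditions: second-generation Grubbs catalyst RuCl2(=CHPh)(PCy3)(H2IMes) (10 mol%, two portions), toluene (2 mM), 80 °C, Ar sparge; then concentrate to 0.05 M, H2 (7 bar), 70 °C, same vessel
Reagents that add atoms: none
Why: The ruthenium benzylidene exchanges onto one aryl vinyl group (the ring B 2-aryloxystyrene can hold the metal as a chelated benzylidene), undergoes (2+2) cycloaddition with the other vinyl group and cycloreversion of the ruthenacyclobutane, and so forms the C=C bond between the two benzylic carbons with loss of ethylene; under H2 the same ruthenium charge becomes a ruthenium hydride that saturates this stilbene to the CH2–CH2 bridge. The closest known reactions are macrocyclising ring-closing metathesis of dienes, the metathesis of styrenes to stilbenes and tandem metathesis–hydrogenation with one charge of ruthenium carbene. The one ring closed is the 18-membered macrocycle, closed by ring-closing metathesis of two terminal aryl vinyl groups with the new bond endocyclic. No stereocentre is formed and the alkene geometry of 12 is erased by the hydrogenation. The step needs ring closure to win over chain growth, which the 2 mM dilution, the removal of ethylene and the chain folded at the two diaryl ether oxygens and at the ortho-substituted ring B should secure, and it needs reduction of the alkene but not of the aryl ketone, which the base-free ruthenium hydride conditions should secure.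

Step 8
Reactants: 13 tri-O-methylmarchantin G
Product: 14 marchantin G
Conditions: BBr3 (8 equiv), CH2Cl2, −78 °C to rt; then H2O
Reagents that add atoms: none
Why: Lewis acid-mediated O-demethylation, in which bromide attacks the O-methyl carbon of each boron–ether adduct, should free the three phenols under conditions to which diaryl ethers and the aryl benzyl ketone are stable.

Compound list
1 | methyl 3-hydroxy-4,5-dimethoxybenzoate | COC(=O)c1cc(O)c(OC)c(OC)c1 | starting material
2 | (4-ethenylphenyl)boronic acid | OB(O)c1ccc(C=C)cc1 | starting material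
3 | methyl 3-(4-ethenylphenoxy)-4,5-dimethoxybenzoate | COC(=O)c1cc(Oc2ccc(C=C)cc2)c(OC)c(OC)c1 | intermediate
4 | 3-(4-ethenylphenoxy)-N,4,5-trimethoxy-N-methylbenzamide | CON(C)C(=O)c1cc(Oc2ccc(C=C)cc2)c(OC)c(OC)c1 | intermediate
5 | 2-fluoro-3-methoxybenzaldehyde | COc1cccc(C=O)c1F | starting material
6 | 3-(hydroxymethyl)phenol | OCc1cccc(O)c1 | starting material
7 | 2-[3-(hydroxymethyl)phenoxy]-3-methoxybenzaldehyde | COc1cccc(C=O)c1Oc1cccc(CO)c1 | intermediate
8 | [3-(2-ethenyl-6-methoxyphenoxy)phenyl]methanol | COc1cccc(C=C)c1Oc1cccc(CO)c1 | intermediate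
9 | 2-[3-(chloromethyl)phenoxy]-1-ethenyl-3-methoxybenzene | COc1cccc(C=C)c1Oc1cccc(CCl)c1 | intermediate
10 | [3-(2-ethenyl-6-methoxyphenoxy)benzyl]magnesium chloride (not isolated) | COc1cccc(C=C)c1Oc1cccc(C[Mg]Cl)c1 | intermediate
11 | 2-[3-(2-ethenyl-6-methoxyphenoxy)phenyl]-1-[3-(4-ethenylphenoxy)-4,5-dimethoxyphenyl]ethan-1-one | C=Cc1ccc(cc1)Oc1cc(cc(OC)c1OC)C(=O)Cc1cccc(c1)Oc1c(OC)cccc1C=C | intermediate
12 | macrocyclic E-stilbene ketone: tri-O-methylmarchantin G with CH=CH in place of the CH2–CH2 bridge between rings A and B (not isolated) | O=C1Cc2cccc(c2)Oc2c(OC)cccc2/C=C/c2ccc(cc2)Oc2cc1cc(OC)c2OC | intermediate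
13 | tri-O-methylmarchantin G (methyl ethers on the ring B phenol and on both ring D phenols) | O=C1Cc2cccc(c2)Oc2c(OC)cccc2CCc2ccc(cc2)Oc2cc1cc(OC)c2OC | intermediate
14 | marchantin G | O=C1Cc2cccc(c2)Oc2c(O)cccc2CCc2ccc(cc2)Oc2cc1cc(O)c2O | target

Total step count: 8. Longest linear sequence: 6 steps (steps 3, 4, 5, 6, 7 and 8).

Steps most likely to fail

Risk 1 (step 7): intermolecular metathesis between two chains may outrun ring closure and give stilbene-linked oligomers that return to the equilibrium only slowly, or the ruthenium carbene may decay at high dilution before ring closure and hydrogenation are complete. The fallback forms the same bond by carbonyl olefination with the ketone masked. Setting out from 11, reduction (NaBH4, MeOH/THF, 0 °C) should give the racemic secondary alcohol F1, and silylation (TBSCl, imidazole, DMF) the silyl ether F2. Lemieux–Johnson cleavage of both vinyl groups (OsO4 cat., NaIO4, 2,6-lutidine, dioxane/H2O) should give the dialdehyde F3. Intramolecular McMurry coupling with low-valent titanium (TiCl4, Zn, pyridine, THF, reflux, slow addition) should then close the ring to the macrocyclic stilbene silyl ether F4. TBAF (THF) should free the macrocyclic stilbene carbinol F5, and Dess–Martin periodinane (CH2Cl2) brings the sequence back to the route at 12, which is isolated here and hydrogenated over Pd/C (H2, 1 atm, EtOAc) to 13.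

Risk 2 (step 6): Wurtz-type homocoupling of the benzylic chloride during magnesium insertion may consume 9 before the organometallic reaches the amide. The fallback avoids a benzylic organometallic by using a sulfone-stabilised carbanion. Setting out from 9, displacement with PhSO2Na (DMF, 60 °C) should give the benzyl phenyl sulfone F6. Deprotonation (n-BuLi, THF, −78 °C) and acylation with 4 should give the racemic β-keto sulfone F7. Reductive desulfonylation (Zn dust, AcOH, THF, rt) comes back to the route at 11.

Risk 3 (step 1): protodeboronation and oxidative homocoupling of the boronic acid may outpace the C–O coupling of the ortho-methoxy phenol. The fallback builds the same ether by SNAr and installs the vinyl group afterwards. Setting out from 1, reaction with 4-fluorobenzaldehyde (K2CO3, DMF, 120 °C) should give methyl 3-(4-formylphenoxy)-4,5-dimethoxybenzoate F8. Wittig methylenation (Ph3PCH3Br, KOtBu, THF, 0 °C to rt) comes back to the route at 3.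

Further compounds
F1 | step 7 | 2-[3-(2-ethenyl-6-methoxyphenoxy)phenyl]-1-[3-(4-ethenylphenoxy)-4,5-dimethoxyphenyl]ethan-1-ol (racemic) | OC(Cc1cccc(c1)Oc1c(OC)cccc1C=C)c1cc(Oc2ccc(C=C)cc2)c(OC)c(OC)c1
F2 | step 7 | tert-butyldimethylsilyl ether of F1 (racemic) | CC(C)(C)[Si](C)(C)OC(Cc1cccc(c1)Oc1c(OC)cccc1C=C)c1cc(Oc2ccc(C=C)cc2)c(OC)c(OC)c1
F3 | step 7 | dialdehyde from F2 with CHO in place of each vinyl group (racemic) | CC(C)(C)[Si](C)(C)OC(Cc1cccc(c1)Oc1c(OC)cccc1C=O)c1cc(Oc2ccc(C=O)cc2)c(OC)c(OC)c1
F4 | step 7 | macrocyclic E-stilbene tert-butyldimethylsilyl ether (racemic) | CC(C)(C)[Si](C)(C)OC1Cc2cccc(c2)Oc2c(OC)cccc2/C=C/c2ccc(cc2)Oc2cc1cc(OC)c2OC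
F5 | step 7 | macrocyclic E-stilbene carbinol (racemic) | OC1Cc2cccc(c2)Oc2c(OC)cccc2/C=C/c2ccc(cc2)Oc2cc1cc(OC)c2OC
F6 | step 6 | 1-ethenyl-3-methoxy-2-{3-[(phenylsulfonyl)methyl]phenoxy}benzene | C=Cc1cccc(OC)c1Oc1cccc(CS(=O)(=O)c2ccccc2)c1
F7 | step 6 | 2-[3-(2-ethenyl-6-methoxyphenoxy)phenyl]-1-[3-(4-ethenylphenoxy)-4,5-dimethoxyphenyl]-2-(phenylsulfonyl)ethan-1-one (racemic) | C=Cc1ccc(cc1)Oc1cc(cc(OC)c1OC)C(=O)C(c1cccc(c1)Oc1c(OC)cccc1C=C)S(=O)(=O)c1ccccc1
F8 | step 1 | methyl 3-(4-formylphenoxy)-4,5-dimethoxybenzoate | COC(=O)c1cc(Oc2ccc(C=O)cc2)c(OC)c(OC)c1
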